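(The data were generated by integration for an exercise; noise was put on by code.)

One percentage point of substrate was the unit I counted in, and I followed it as a crowd of molecules reaching a fork: once used, a molecule either stood as target or stood as something the readings did not show.

| flask | substrate | free catalyst | temperature | remark | time |
|---|---|---|---|---|---|
| teal | 0.61 M (in portions, 4) | 1.4 mM | 35 °C | run made earlier; portions every 12 min |  |
| blue | 0.61 M (in portions, 4) | 2 mM | 46 °C | run made earlier; portions every 12 min |  |
| gamma | 0.61 M (in portions, 4) | 2.7 mM | 40 °C | the portions of substrate follow each other after 12 min, the first at the start | 1.0 h |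
| zeta | 0.61 M | 2.7 mM | 40 °C | everything together at the start | 1.0 h |

| run | time / min | target / % | substrate / % |
|---|---|---|---|
| teal | 3.00 | 0 | 25 |
| teal | 5.00 | 0 | 25 |
| teal | 8.00 | 0 | 27 |
| teal | 12.0 | 4 | 23 |
| teal | 20.0 | 1 | 47 |
| teal | 40.0 | 8 | 94 |
| blue | 3.00 | 3 | 24 |
| blue | 5.00 | 1 | 23 |
| blue | 8.00 | 3 | 20 |
| blue | 12.0 | 3 | 17 |
| blue | 20.0 | 7 | 38 |
| blue | 40.0 | 15 | 74 |

(each reading ± 1.5 percentage points)



- which one finishes higher in amount of target, in percent of the substrate charged ("neither" within 2 percentage points) (gamma / zeta / neither)
- amount of target at the end, in percent of the substrate charged, gamma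
- amount of target at the end, in percent of the substrate charged, zeta

I read the last rows, at 40.0 min, after the last portion. In blue, at 46 °C, substrate stood at 74% and target at 15%, so target over substrate used was 57.7%. I called this ratio φ, the kept share, the chance that a used molecule is found as target; others would call it selectivity. The teal row, at 35 °C, showed target 8% against 6.00% used, slightly more target than substrate used. With a scatter of 1.5 percentage points per reading, I read that as a kept share near one, so the unseen branch showed in blue but not in teal.

Column against column, substrate used per mM of catalyst differed between the runs. Since gamma's temperature lay near the middle, I took the geometric mean of the two, scaled it to 2.7 mM and 1.0 h, and reckoned 30.2% used in gamma. Blue's φ then gave 17.4% of target, which I held as the low side, and I expected zeta higher.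

The forecast chose zeta, with 29% for gamma (range 22% to 36%) and 39% for zeta (26% to 48%); in its words, “Target formation speeds up as substrate accumulates”. My gamma figure lay below its range.

The flasks gave 24.0% in gamma and 28.7% in zeta.

    substrate + free catalyst ⇌ catalyst intermediate A (K = 4.40 M⁻¹, k = 7.30 M⁻¹ min⁻¹, Ea = 68.0 kJ mol⁻¹, ΔH = 52.0 kJ mol⁻¹)
    catalyst intermediate A ⇌ catalyst intermediate B (K = 0.200, k = 12.0 min⁻¹, Ea = 71.0 kJ mol⁻¹, ΔH = −49.0 kJ mol⁻¹)
    catalyst intermediate B → free catalyst + target (k = 68.0 min⁻¹, Ea = 74.0 kJ mol⁻¹)
    target ⇌ isomer of the product (K = 1.20, k = 0.0290 min⁻¹, Ea = 101 kJ mol⁻¹, ΔH = −2.00 kJ mol⁻¹)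
    (constants at 40 °C)

Neither flask had come to rest at 1.0 h: gamma still held 63% of its charged substrate unbound, and zeta 52%. Blue's φ on the substrate actually used gave 21.5% for gamma and 27.6% for zeta. The isomer of the product stood at 13.2% in gamma and 19.0% in zeta. In gamma, target and isomer of the product relax by their step alone with a half-life of 0.217 h, short against the run, yet at 1.00 h target was still being made 1.89 times faster than it was used up, each step taken net. Left until 10.0 h, gamma's substrate fell to 0.0198%, and target reached 45.5% in gamma and 45.5% in zeta, with gamma's isomer at 54.5%.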